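**Retrosynthetic overview**

1. Numbering (bicyclo[5.3.0]decane): C1 = methyl-bearing quaternary ring-fusion carbon, C2 = CH2, C3/C4 = epoxide carbons (CH3 on C4), C5 = CH2, C6 = benzoyloxy carbon, C7 = ring-fusion CH, C8 = C(OH)(i-Pr), C9/C10 = CH2; seven-membered ring C1–C7, five-membered ring C1/C7–C10. The target is the (1R,3S,4R,6S,7S,8R) isomer.
2. Endgame: benzoate 16 ⇐ epoxy diol 15 ⇐ (C6–OH-directed epoxidation) ene-diol 14 ⇐ (i-Pr–M addition to C8=O) hydroxy ketone 13 ⇐ (hydroboration of C6=C7, CO2Me → CH3, deketalisation) cyclohepta-1,4-diene ester 7.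
3. Key disconnection: bonds C1–C2 and C4–C5 of the seven-membered ring of 7 ⇐ 1-vinylcyclopentene 3 (C1, C7–C10, C6, C5) + vinylcarbenoid from 5 (C2, C3, C4), by Rh(II) cyclopropanation and Cope rearrangement of cis-divinylcyclopropane 6 (formal (4+3) cycloaddition).
4. Enabling feature: in the seven-membered ring the epoxide pair C3/C4 and the cis H/O pair C7/C6 are 1,4-related across the lone CH2 C5 and lie opposite the sp3–sp3 bond C1–C2. The ring is therefore a cyclohepta-1,4-diene (C3=C4, C6=C7) in retron form: a divinylcyclopropane rearrangement makes its C1–C2 bond and quaternary C1, and C4–C5–C6 is the former cyclopropane.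
5. Ring order: the five-membered ring is bought with 1; the seven-membered ring is closed last, in step 4; the oxirane (functional group, not skeleton) follows in step 11.

Key step: step 4

Remark: the sense of asymmetric induction in step 4 is set by the catalyst. The enantiomer of Rh2(PTAD)4 that gives (1S,2S)-6, and hence (1R)-7, is chosen by trial.

**Route**

Step 1
Reactants: 1 2-bromo-3-methylcyclopent-2-en-1-one
Product: 2 6-bromo-7-methyl-1,4-dioxaspiro[4.4]non-6-ene
Conditions: ethylene glycol, p-TsOH (cat.), benzene, reflux, Dean–Stark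
Reagents that add atoms: ethylene glycol, OCCO
Why: Acid-catalysed ketalisation with azeotropic water removal, the established entry to α-bromo enone ketals, should mask the future C8 carbonyl and turn the enone into an electron-rich ring alkene, the bromine holding the double bond in place; no stereocentre is formed.

Step 2
Reactants: 2 6-bromo-7-methyl-1,4-dioxaspiro[4.4]non-6-ene
Product: 3 6-ethenyl-7-methyl-1,4-dioxaspiro[4.4]non-6-ene
Conditions: tributyl(vinyl)stannane, Pd(PPh3)4 (5 mol%), BHT (trace), toluene, 100 °C
Reagents that add atoms: tributyl(vinyl)stannane, C=C[Sn](CCCC)(CCCC)CCCC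
Why: Stille cross-coupling of an alkenyl bromide with a vinylstannane should give the 1-vinylcycloalkene under neutral conditions that leave the ketal untouched; no stereocentre is formed.

Step 3
Reactants: 4 methyl but-3-enoate
Product: 5 methyl 2-diazobut-3-enoate
Conditions: p-ABSA, DBU, MeCN, 0 °C; pentane extraction; used at once as a cold solution
Reagents that add atoms: 4-acetamidobenzenesulfonyl azide, CC(=O)Nc1ccc(cc1)S(=O)(=O)N=[N+]=[N-]
Why: Regitz diazo transfer to the dienolate of a β,γ-unsaturated ester is the standard preparation of vinyldiazoacetates, and immediate use avoids the known cyclisation of 5 to a pyrazole.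

Step 4
Reactants: 3 6-ethenyl-7-methyl-1,4-dioxaspiro[4.4]non-6-ene; 5 methyl 2-diazobut-3-enoate
Product: 7 methyl (1R)-8,8-(ethylenedioxy)-1-methylbicyclo[5.3.0]deca-3,6-diene-4-carboxylate, via cis-divinylcyclopropane 6 (not isolated)
Conditions: Rh2(PTAD)4 (1 mol%, the enantiomer that gives the drawn configuration), 5 (2.5 equiv, slow addition), 2,2-dimethylbutane, −20 °C → rt; then toluene, 80 °C
Reagents that add atoms: none
Why: The Rh(II) donor/acceptor carbenoid from 5 should cyclopropanate the only accessible alkene of 3, the monosubstituted vinyl group (the ring alkene is tetrasubstituted), with its vinyl donor cis to the cyclopentenyl group, and the resulting cis-divinylcyclopropane 6 then undergoes Cope rearrangement through the obligatory boat transition state on warming. The closest known reaction type is the Rh(II)-catalysed tandem cyclopropanation/Cope rearrangement (formal (4+3) cycloaddition) of vinyldiazoacetates with dienes, including 1-vinyl-2-methylcycloalkenes that deliver an angular methyl-bearing quaternary carbon. The seven-membered ring closes by the concerted [3,3] shift: the σ-bond C1–C2 forms between the unsubstituted vinyl terminus and the methyl-bearing ring carbon while the cyclopropane bond C4–C6 breaks, a three-to-seven ring enlargement rather than an endo or exo cyclisation of a chain. The single new stereocentre C1 is controlled by the catalyst, which fixes the absolute configuration (1S,2S) of 6; the boat geometry transfers it stereospecifically to C1 (R) while the cyclopropane stereocentres vanish. The step needs site selectivity (secured by the tetrasubstituted ring alkene), cis-diastereoselectivity in the cyclopropanation (inherent to donor/acceptor carbenoids, ester trans to the alkene substituent), enantioselectivity (chiral Rh(II) carboxylate) and preference for cyclopropanation over oxonium-ylide formation at the ketal (favoured by the alkene selectivity of vinylcarbenoids); the Z-methyl group at the reacting terminus raises the Cope barrier, hence the thermal finish.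

Step 5
Reactants: 7 methyl (1R)-8,8-(ethylenedioxy)-1-methylbicyclo[5.3.0]deca-3,6-diene-4-carboxylate
Product: 9 methyl (1R,6S,7S)-8,8-(ethylenedioxy)-6-hydroxy-1-methylbicyclo[5.3.0]dec-3-ene-4-carboxylate, via C6-alkylborane 8 (not isolated)
Conditions: BH3·THF (1.5 equiv), THF, 0 °C; then 30% H2O2, aq. NaOAc, 0 °C
Reagents that add atoms: hydrogen peroxide, OO (hydroxyl oxygen); borane–THF, B.C1CCOC1 (boron of 8 only)
Why: Hydroboration–oxidation should take the electron-rich trisubstituted C6=C7 alkene in preference to the conjugated ester alkene C3=C4, place boron on the less substituted C6, and add syn from the face anti to the pseudo-axial C1 methyl group (as in Δ5-steroids and 7a-methylhydrindenes), so that C7–H and C6–OH (oxidation with retention) end up cis to each other and the ring fusion trans.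

Step 6
Reactants: 9 methyl (1R,6S,7S)-8,8-(ethylenedioxy)-6-hydroxy-1-methylbicyclo[5.3.0]dec-3-ene-4-carboxylate
Product: 10 (1R,6S,7S)-8,8-(ethylenedioxy)-4-(hydroxymethyl)-1-methylbicyclo[5.3.0]dec-3-en-6-ol
Conditions: DIBAL-H (4 equiv), CH2Cl2, −78 → 0 °C; Rochelle salt work-up
Reagents that add atoms: none
Why: DIBAL-H 1,2-reduction of an α,β-unsaturated ester should give the allylic alcohol without touching the ketal or any stereocentre.

Step 7
Reactants: 10 (1R,6S,7S)-8,8-(ethylenedioxy)-4-(hydroxymethyl)-1-methylbicyclo[5.3.0]dec-3-en-6-ol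
Product: 11 (1R,6S,7S)-4-(chloromethyl)-8,8-(ethylenedioxy)-1-methylbicyclo[5.3.0]dec-3-en-6-ol
Conditions: NCS, Me2S, CH2Cl2, −20 → 0 °C (no amine base)
Reagents that add atoms: N-chlorosuccinimide, O=C1CCC(=O)N1Cl
Why: Corey–Kim chlorination converts only the allylic alcohol into the chloride (chloride collapse of the allylic alkoxysulfonium salt), while the saturated secondary C6 hydroxyl is returned unchanged on work-up because no base is present to trigger oxidation.

Step 8
Reactants: 11 (1R,6S,7S)-4-(chloromethyl)-8,8-(ethylenedioxy)-1-methylbicyclo[5.3.0]dec-3-en-6-ol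
Product: 12 (1R,6S,7S)-8,8-(ethylenedioxy)-1,4-dimethylbicyclo[5.3.0]dec-3-en-6-ol
Conditions: LiEt3BH (3 equiv), THF, 0 °C → rt; aqueous work-up
Reagents that add atoms: none
Why: Direct SN2 hydride displacement of the primary allylic chloride by Super-Hydride should give the C4 methyl group without allylic transposition, completing the removal of the ester that activated the carbenoid and shielded C3=C4 in step 5.

Step 9
Reactants: 12 (1R,6S,7S)-8,8-(ethylenedioxy)-1,4-dimethylbicyclo[5.3.0]dec-3-en-6-ol
Product: 13 (1R,6S,7S)-6-hydroxy-1,4-dimethylbicyclo[5.3.0]dec-3-en-8-one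
Conditions: PPTS (cat.), THF/H2O (4:1), 40 °C
Reagents that add atoms: water, O
Why: Mild acid hydrolysis of the dioxolane should release the C8 ketone, the weak acid and moderate temperature being chosen to avoid dehydration of the β-hydroxy ketone and epimerisation at C7.

Step 10
Reactants: 13 (1R,6S,7S)-6-hydroxy-1,4-dimethylbicyclo[5.3.0]dec-3-en-8-one
Product: 14 (1R,6S,7S,8R)-1,4-dimethyl-8-(propan-2-yl)bicyclo[5.3.0]dec-3-ene-6,8-diol
Conditions: i-PrMgCl (3.5 equiv), LaCl3·2LiCl (1.1 equiv), THF, −20 → 0 °C; then H2O
Reagents that add atoms: isopropylmagnesium chloride, CC(C)[Mg]Cl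
Why: Lanthanide-promoted Grignard 1,2-addition (suppressing enolisation and β-hydride reduction; one equivalent is consumed by the C6–OH) should occur on the cyclopentanone face of C7–H, anti to the C7–C6 bond and to the pseudo-axial C1 methyl group, which places the C8 hydroxyl cis to the C1 methyl (8R).

Step 11
Reactants: 14 (1R,6S,7S,8R)-1,4-dimethyl-8-(propan-2-yl)bicyclo[5.3.0]dec-3-ene-6,8-diol
Product: 15 (1R,3S,4R,6S,7S,8R)-3,4-epoxy-1,4-dimethyl-8-(propan-2-yl)bicyclo[5.3.0]decane-6,8-diol
Conditions: VO(acac)2 (5 mol%), t-BuOOH (1.5 equiv), CH2Cl2, 0 °C → rt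
Reagents that add atoms: tert-butyl hydroperoxide, CC(C)(C)OO
Why: Vanadium-catalysed hydroxyl-directed epoxidation of the homoallylic alcohol should deliver oxygen to the C3=C4 face syn to the C6 hydroxyl, which is also the face anti to the C1 methyl group (matched), setting C3 (S) and C4 (R).

Step 12
Reactants: 15 (1R,3S,4R,6S,7S,8R)-3,4-epoxy-1,4-dimethyl-8-(propan-2-yl)bicyclo[5.3.0]decane-6,8-diol
Product: 16 (1R,3S,4R,6S,7S,8R)-3,4-epoxy-8-hydroxy-1,4-dimethyl-8-(propan-2-yl)bicyclo[5.3.0]decan-6-yl benzoate
Conditions: BzCl (1.5 equiv), pyridine, DMAP (cat.), CH2Cl2, 0 °C → rt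
Reagents that add atoms: benzoyl chloride, O=C(Cl)c1ccccc1
Why: DMAP-catalysed acylation should esterify the secondary C6 hydroxyl only, the tertiary C8 hydroxyl being too hindered and the epoxide inert under these buffered conditions.

**Compound list**

1 | 2-bromo-3-methylcyclopent-2-en-1-one | CC1=C(Br)C(=O)CC1 | starting material
2 | 6-bromo-7-methyl-1,4-dioxaspiro[4.4]non-6-ene | CC1=C(Br)C2(CC1)OCCO2 | intermediate
3 | 6-ethenyl-7-methyl-1,4-dioxaspiro[4.4]non-6-ene | CC1=C(C=C)C2(CC1)OCCO2 | intermediate
4 | methyl but-3-enoate | COC(=O)CC=C | starting material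
5 | methyl 2-diazobut-3-enoate | COC(=O)C(=[N+]=[N-])C=C | intermediate
6 | methyl (1S,2S)-1-ethenyl-2-(7-methyl-1,4-dioxaspiro[4.4]non-6-en-6-yl)cyclopropane-1-carboxylate (cis-divinylcyclopropane) | COC(=O)[C@]1(C=C)C[C@H]1C2=C(C)CCC23OCCO3 | intermediate (not isolated)
7 | methyl (1R)-8,8-(ethylenedioxy)-1-methylbicyclo[5.3.0]deca-3,6-diene-4-carboxylate | C1COC2(O1)CC[C@]3(C)CC=C(C(=O)OC)CC=C32 | intermediate
8 | methyl (1R,6S,7R)-6-boranyl-8,8-(ethylenedioxy)-1-methylbicyclo[5.3.0]dec-3-ene-4-carboxylate (C6-alkylborane) | C1COC2(O1)CC[C@]3(C)CC=C(C(=O)OC)C[C@H](B)[C@H]32 | intermediate (not isolated)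
9 | methyl (1R,6S,7S)-8,8-(ethylenedioxy)-6-hydroxy-1-methylbicyclo[5.3.0]dec-3-ene-4-carboxylate | C1COC2(O1)CC[C@]3(C)CC=C(C(=O)OC)C[C@H](O)[C@H]32 | intermediate
10 | (1R,6S,7S)-8,8-(ethylenedioxy)-4-(hydroxymethyl)-1-methylbicyclo[5.3.0]dec-3-en-6-ol | C1COC2(O1)CC[C@]3(C)CC=C(CO)C[C@H](O)[C@H]32 | intermediate
11 | (1R,6S,7S)-4-(chloromethyl)-8,8-(ethylenedioxy)-1-methylbicyclo[5.3.0]dec-3-en-6-ol | C1COC2(O1)CC[C@]3(C)CC=C(CCl)C[C@H](O)[C@H]32 | intermediate
12 | (1R,6S,7S)-8,8-(ethylenedioxy)-1,4-dimethylbicyclo[5.3.0]dec-3-en-6-ol | C1COC2(O1)CC[C@]3(C)CC=C(C)C[C@H](O)[C@H]32 | intermediate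
13 | (1R,6S,7S)-6-hydroxy-1,4-dimethylbicyclo[5.3.0]dec-3-en-8-one | O=C1CC[C@]2(C)CC=C(C)C[C@H](O)[C@H]21 | intermediate
14 | (1R,6S,7S,8R)-1,4-dimethyl-8-(propan-2-yl)bicyclo[5.3.0]dec-3-ene-6,8-diol | CC(C)[C@]1(O)CC[C@]2(C)CC=C(C)C[C@H](O)[C@H]21 | intermediate
15 | (1R,3S,4R,6S,7S,8R)-3,4-epoxy-1,4-dimethyl-8-(propan-2-yl)bicyclo[5.3.0]decane-6,8-diol | CC(C)[C@]1(O)CC[C@]2(C)C[C@@H]3O[C@]3(C)C[C@H](O)[C@H]21 | intermediate
16 | (1R,3S,4R,6S,7S,8R)-3,4-epoxy-8-hydroxy-1,4-dimethyl-8-(propan-2-yl)bicyclo[5.3.0]decan-6-yl benzoate | CC(C)[C@]1(O)CC[C@]2(C)C[C@@H]3O[C@]3(C)C[C@H](OC(=O)c3ccccc3)[C@H]21 | target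

**Step count**

Total: 12 steps. Longest linear sequence: 11 steps (1, 2, 4–12); step 3 is a one-step branch.

**Three steps most likely to fail**

Step 4 (key step). The carbenoid may be diverted before it reaches the hindered vinyl group (self-condensation of the diazo compound, oxonium-ylide formation at the ketal oxygens). The Cope rearrangement of the Z-methyl-substituted divinylcyclopropane may stall, or enantiofacial discrimination may be insufficient. The fallback separates carbene transfer from the hindered diene; it sets out from 5 and 2 and comes back at 6, hence 7. Compound 5 is decomposed by Rh2(PTAD)4 of the required handedness in the presence of commercial vinylboronic acid pinacol ester, an unhindered monosubstituted alkene, which should give the cyclopropylboronate methyl (1R,2R)-1-ethenyl-2-(4,4,5,5-tetramethyl-1,3,2-dioxaborolan-2-yl)cyclopropane-1-carboxylate F1 with boron cis to the vinyl group. A stereoretentive Suzuki–Miyaura coupling of F1 with alkenyl bromide 2 (Pd(OAc)2, SPhos, K3PO4, toluene/H2O, 90 °C) should then give 6, which rearranges to 7 at the coupling temperature or on further heating.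

Step 5. If the hindered C6=C7 alkene reacts sluggishly, chemoselectivity may be lost through borane attack on the conjugated ester, or discrimination between the two faces of C6=C7 may be insufficient. The fallback removes the ester first and sets C7 by enolate protonation; it sets out from 7 and comes back at 13. DIBAL-H should reduce 7 to the allylic alcohol [(1R)-8,8-(ethylenedioxy)-1-methylbicyclo[5.3.0]deca-3,6-dien-4-yl]methanol F2. Sulfation with SO3·pyridine followed by LiAlH4 (allylic deoxygenation) should give (1R)-8,8-(ethylenedioxy)-1,4-dimethylbicyclo[5.3.0]deca-3,6-diene F3. Mild acid hydrolysis (oxalic acid, THF/H2O) should give the dienone (1R)-1,4-dimethylbicyclo[5.3.0]deca-3,6-dien-8-one F4. Weitz–Scheffer epoxidation (H2O2, NaOH, MeOH, 0 °C) should attack only the enone double bond, anti to the C1 methyl group, and give the epoxy ketone (1R,6S,7R)-6,7-epoxy-1,4-dimethylbicyclo[5.3.0]dec-3-en-8-one F5. SmI2 (THF/MeOH, −90 °C) should cleave the C7–O bond and give 13, with C6 keeping the epoxide oxygen and C7 set by protonation of the samarium enolate.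

Step 10. The hindered cyclopentanone may enolise, the isopropyl reagent may transfer a β-hydride (reduction instead of addition), or the β-alkoxide may undergo retro-aldol cleavage. The fallback uses an sp2 nucleophile and a separate reduction; it sets out from 13 and comes back at 14. Isopropenylmagnesium bromide with anhydrous CeCl3 (THF, −78 °C), which is smaller, less basic and cannot deliver a β-hydride, should add from the same face and give (1R,6S,7S,8S)-1,4-dimethyl-8-(prop-1-en-2-yl)bicyclo[5.3.0]dec-3-ene-6,8-diol F6. Hydrogenation with Wilkinson's catalyst (H2, benzene) should reduce only the 1,1-disubstituted alkene and leave the trisubstituted ring alkene, giving 14.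

**Further compounds**

F1 | step 4 | methyl (1R,2R)-1-ethenyl-2-(4,4,5,5-tetramethyl-1,3,2-dioxaborolan-2-yl)cyclopropane-1-carboxylate | COC(=O)[C@]1(C=C)C[C@H]1B2OC(C)(C)C(C)(C)O2
F2 | step 5 | [(1R)-8,8-(ethylenedioxy)-1-methylbicyclo[5.3.0]deca-3,6-dien-4-yl]methanol | C1COC2(O1)CC[C@]3(C)CC=C(CO)CC=C32
F3 | step 5 | (1R)-8,8-(ethylenedioxy)-1,4-dimethylbicyclo[5.3.0]deca-3,6-diene | C1COC2(O1)CC[C@]3(C)CC=C(C)CC=C32
F4 | step 5 | (1R)-1,4-dimethylbicyclo[5.3.0]deca-3,6-dien-8-one | O=C1CC[C@]2(C)CC=C(C)CC=C12
F5 | step 5 | (1R,6S,7R)-6,7-epoxy-1,4-dimethylbicyclo[5.3.0]dec-3-en-8-one | O=C1CC[C@]2(C)CC=C(C)C[C@@H]3O[C@]312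
F6 | step 10 | (1R,6S,7S,8S)-1,4-dimethyl-8-(prop-1-en-2-yl)bicyclo[5.3.0]dec-3-ene-6,8-diol | CC(=C)[C@]1(O)CC[C@]2(C)CC=C(C)C[C@H](O)[C@H]21
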